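**Retrosynthetic overview**
1. Side chain: the 15-acetate comes from the allylic alcohol; the 13E alkene from zirconium-catalysed carboalumination and formaldehyde trapping of a C-13/C-14 terminal alkyne, itself made from a C-9 propargyl group by one-carbon homologation.
2. C-8 and C-9: the carbinol comes from equatorial methyl addition to a C-8 ketone; the C-9–C-11 bond from alkylation of the C-8/C-9 enolate, which only the enol acetate of the cycloadduct can deliver regiospecifically.
3. Rings A and B are formed together in one enantioselective intramolecular Diels–Alder reaction of an acyclic trienal (new bonds C-5–C-10 and C-6–C-7); the formyl group on C-6 is a temporary activator, removed by decarbonylation.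
4. Enabling feature: ring B (C-5 to C-10) carries oxygen at C-8 and hydrogen at C-9, so it maps onto the diene C-7=C-8(OAc)–C-9=C-10 plus the dienophile C-5=C-6; the cis ring fusion (H-5 and CH3-20 syn) is what a diene with its tether on the Z position of C-10 must give.
5. The triene comes from 2,2-dimethylpent-4-enal (C-1 to C-6) and (Z)-4-iodopent-3-en-2-one (C-7 to C-10 and C-20) by B-alkyl Suzuki–Miyaura coupling.

Key step: step 6

Remark on the structure: in labdane numbering the SMILES is (5R,8S,9R,10S), i.e. a cis-fused decalin with H-5, CH3-20, the C-9 side chain and 8-OH all on the same face; the route is built for this isomer, not for the common trans-fused 8α-hydroxy labdane. Atom positions are written C-n (labdane numbering), compounds as plain numbers.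

**Route**

Step 1
Reactants: 1 2,2-dimethylpent-4-enal
Product: 2 (2E)-4,4-dimethylhepta-2,6-dienal
Conditions: Ph3P=CHCHO (1.2 equiv), toluene, 90 °C
Reagents that add atoms: (triphenylphosphoranylidene)acetaldehyde (O=CC=P(c1ccccc1)(c1ccccc1)c1ccccc1)
Why: Wittig olefination with the stabilised formylmethylene ylide homologates the non-enolisable neopentyl aldehyde by two carbons and should give the (E)-enal, with no stereocentre formed.

Step 2
Reactants: 2 (2E)-4,4-dimethylhepta-2,6-dienal
Product: 3 (5E)-7,7-dimethoxy-4,4-dimethylhepta-1,5-diene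
Conditions: HC(OMe)3 (3 equiv), MeOH, PPTS (5 mol%), rt
Reagents that add atoms: trimethyl orthoformate (COC(OC)OC); methanol (CO)
Why: Acid-catalysed acetalisation, with the orthoformate as water scavenger, masks the enal so that it survives hydroboration and LiN(iPr)2, and the E double bond is not touched.

Step 3
Reactants: 4 pent-3-yn-2-one
Product: 5 (3Z)-4-iodopent-3-en-2-one
Conditions: NaI (1.5 equiv), AcOH, rt, dark
Reagents that add atoms: sodium iodide ([Na+].[I-])
Why: Anti hydroiodination of the ynone (conjugate addition of iodide, then protonation) is known to give the (Z)-β-iodoenone kinetically, which fixes the later inside position of the tether on C-10.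

Step 4
Reactants: 3 (5E)-7,7-dimethoxy-4,4-dimethylhepta-1,5-diene; 5 (3Z)-4-iodopent-3-en-2-one
Product: 7 (3Z,9E)-11,11-dimethoxy-4,8,8-trimethylundeca-3,9-dien-2-one, via B-alkyl-9-BBN borane 6 (not isolated)
Conditions: 9-BBN (1.1 equiv), THF, 0 °C to rt; then 5, PdCl2(dppf) ([1,1'-bis(diphenylphosphino)ferrocene]dichloropalladium, 5 mol%), AsPh3 (5 mol%), aq. K3PO4 (3 equiv), DMF, rt, dark
Reagents that add atoms: none
Why: 9-BBN hydroborates only the terminal alkene (boron on C-1), and the B-alkyl Suzuki–Miyaura coupling of the primary alkylborane with the vinyl iodide proceeds with retention, so the tether ends up cis to the acetyl group (Z).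

Step 5
Reactants: 7 (3Z,9E)-11,11-dimethoxy-4,8,8-trimethylundeca-3,9-dien-2-one
Product: 9 (3Z,9E)-11,11-dimethoxy-4,8,8-trimethylundeca-1,3,9-trien-2-yl acetate, via lithium dienolate 8 (not isolated)
Conditions: LiN(iPr)2 (1.1 equiv), THF, −78 °C; inverse addition to Ac2O (3 equiv), −78 to 0 °C
Reagents that add atoms: acetic anhydride (CC(=O)OC(C)=O)
Why: Kinetic enolisation with LiN(iPr)2 takes the α′-methyl protons (cross-conjugated dienolate), and O-acylation of the lithium enolate gives the 2-acetoxy-1,3-diene without touching the Z double bond.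

Step 6
Reactants: 9 (3Z,9E)-11,11-dimethoxy-4,8,8-trimethylundeca-1,3,9-trien-2-yl acetate
Product: 12 (4R,4aR,8aS)-4-formyl-5,5,8a-trimethyl-3,4,4a,5,6,7,8,8a-octahydronaphthalen-2-yl acetate, via trienal 10 (not isolated), via iminium ion 11 (not isolated)
Conditions: (2R,5R)-5-benzyl-2-tert-butyl-3-methylimidazolidin-4-one (20 mol%), CF3CO2H (20 mol%), MeCN/H2O 19:1, 0.05 M, −20 °C to rt
Reagents that add atoms: water (O)
Why: Acid unmasks the enal 10 from its acetal, and condensation with the imidazolidinone gives the (E)-iminium ion 11, in which the LUMO-lowered C-5=C-6 bond adds suprafacially to the diene C-7=C-8(OAc)–C-9=C-10 in a concerted but asynchronous [4+2] step, after which hydrolysis releases 12 and the catalyst; the closest known reaction type is the imidazolidinone-catalysed type 1 intramolecular Diels–Alder reaction of 1,3,9-decatrienals. Ring A closes by the C-5–C-10 bond across the four-carbon tether C-1 to C-4 (folding helped by the C-4 gem-dimethyl group), and ring B closes as the new cyclohexene by the C-5–C-10 and C-6–C-7 bonds, the tether fixing the regiochemistry against the electronic bias of the diene. The tether occupies the inside (Z) position of the diene terminus C-10, so only the transition state with the tether exo and the iminium group endo can be reached, which forces H-5 and CH3-20 cis (cis-fused decalin) and puts the formyl group at C-6 cis to H-5. The absolute configuration of C-5 and C-10 is set by the catalyst, whose benzyl group covers one face of the s-trans (E)-iminium ion, so that by the accepted shielding model the (2R,5R) enantiomer should direct C-10 to the face of C-5 that leads to (5R,10S), the (2S,5S) catalyst leading to the antipode. The step needs the hindered, fully substituted terminus C-10 to react before the enol acetate is hydrolysed or acylates the amine; the γ-quaternary, non-enolisable enal, the intramolecularity and the acid stability of the enol acetate (chosen over a silyl enol ether) are meant to secure this, and the acetoxy group on C-8 leaves the C-8=C-9 enol acetate that later gives the C-9 enolate.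

Step 7
Reactants: 12 (4R,4aR,8aS)-4-formyl-5,5,8a-trimethyl-3,4,4a,5,6,7,8,8a-octahydronaphthalen-2-yl acetate
Product: 13 (4aR,8aS)-5,5,8a-trimethyl-3,4,4a,5,6,7,8,8a-octahydronaphthalen-2-yl acetate
Conditions: RhCl(PPh3)3 (1.1 equiv), toluene, 110 °C
Reagents that add atoms: none
Why: Tsuji–Wilkinson decarbonylation (oxidative addition of the formyl C–H bond, CO extrusion, reductive elimination) replaces the activating formyl group by hydrogen, leaves the neutral enol acetate intact and removes the C-6 stereocentre without touching C-5 or C-10.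

Step 8
Reactants: 13 (4aR,8aS)-5,5,8a-trimethyl-3,4,4a,5,6,7,8,8a-octahydronaphthalen-2-yl acetate
Product: 15 (1R,4aR,8aS)-5,5,8a-trimethyl-1-(prop-2-yn-1-yl)octahydronaphthalen-2(1H)-one, via lithium enolate 14 (not isolated)
Conditions: MeLi (2.1 equiv), DME, 0 °C; then propargyl bromide (1.5 equiv), DMPU, −78 to 0 °C; cold aq. NH4Cl quench
Reagents that add atoms: propargyl bromide (C#CCBr)
Why: Cleavage of the enol acetate with two equivalents of MeLi releases the C-8/C-9 enolate regiospecifically (direct enolisation of the ketone would go towards C-7), and SN2 alkylation with the reactive propargylic bromide should occur on the convex β-face of the cis-decalin, cis to CH3-20, because the α-face of C-9 lies in the fold under the axial C-4 methyl group.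

Step 9
Reactants: 15 (1R,4aR,8aS)-5,5,8a-trimethyl-1-(prop-2-yn-1-yl)octahydronaphthalen-2(1H)-one
Product: 16 (1R,2S,4aR,8aS)-2,5,5,8a-tetramethyl-1-(prop-2-yn-1-yl)decahydronaphthalen-2-ol
Conditions: MeMgBr (3 equiv), anhydrous CeCl3 (3 equiv), THF, −78 to 0 °C
Reagents that add atoms: methylmagnesium bromide (C[Mg]Br)
Why: 1,2-Addition of the Grignard reagent in the presence of CeCl3 (which suppresses enolisation) should occur by equatorial attack on the chair that has the C-9 chain equatorial, because the axial CH3-20 blocks the β-axial trajectory, giving the equatorial 8-CH3 and the axial 8β-OH.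

Step 10
Reactants: 16 (1R,2S,4aR,8aS)-2,5,5,8a-tetramethyl-1-(prop-2-yn-1-yl)decahydronaphthalen-2-ol
Product: 19 (4aS,6aR,10aS,10bR)-4a,7,7,10a-tetramethyldodecahydro-1H-benzo[f]chromen-3-ol (lactol as anomer mixture), via alkenylborane 17 (not isolated), via hydroxy aldehyde 18 (not isolated)
Conditions: Cy2BH (3 equiv), THF, 0 °C to rt; then H2O2, NaOAc buffer, 0 °C to rt
Reagents that add atoms: hydrogen peroxide (OO)
Why: Anti-Markovnikov hydroboration of the terminal alkyne with the hindered dialkylborane and oxidation of the alkenylborane give the aldehyde, which the cis-disposed 8-hydroxyl group traps as the six-membered lactol, so no stereocentre of the core is affected and the anomeric centre is lost in the next step.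

Step 11
Reactants: 19 (4aS,6aR,10aS,10bR)-4a,7,7,10a-tetramethyldodecahydro-1H-benzo[f]chromen-3-ol (lactol)
Product: 20 (1R,2S,4aR,8aS)-1-(but-3-yn-1-yl)-2,5,5,8a-tetramethyldecahydronaphthalen-2-ol
Conditions: dimethyl (1-diazo-2-oxopropyl)phosphonate (1.5 equiv), K2CO3 (3 equiv), MeOH, rt to 45 °C
Reagents that add atoms: dimethyl (1-diazo-2-oxopropyl)phosphonate (COP(=O)(OC)C(=[N+]=[N-])C(C)=O)
Why: Seyferth–Gilbert homologation with the Ohira–Bestmann reagent takes the lactol as a masked aldehyde, since under K2CO3 in methanol it reacts through its ring-opened hydroxy aldehyde tautomer (compound 18 of step 10), which is converted into the terminal alkyne one carbon longer under mildly basic conditions that do not affect C-9.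

Step 12
Reactants: 20 (1R,2S,4aR,8aS)-1-(but-3-yn-1-yl)-2,5,5,8a-tetramethyldecahydronaphthalen-2-ol
Product: 23 (1R,2S,4aR,8aS)-1-[(3E)-5-hydroxy-3-methylpent-3-en-1-yl]-2,5,5,8a-tetramethyldecahydronaphthalen-2-ol, via alkenylalane 21 (not isolated), via lithium alkenylaluminate 22 (not isolated)
Conditions: Me3Al (3.5 equiv), Cp2ZrCl2 (0.25 equiv), CH2Cl2, 0 °C to rt; volatiles removed in vacuo; then n-BuLi (1.2 equiv), THF/hexane, −78 to 0 °C; (CH2O)n, rt; aq. potassium sodium tartrate
Reagents that add atoms: trimethylaluminium (C[Al](C)C); formaldehyde, as paraformaldehyde (C=O)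
Why: Zirconium-catalysed carboalumination (Negishi) adds CH3–Al syn across the terminal alkyne with aluminium on the terminal carbon, and the aluminate formed with n-BuLi transfers the alkenyl group to formaldehyde with retention, which sets the 13E trisubstituted double bond.

Step 13
Reactants: 23 (1R,2S,4aR,8aS)-1-[(3E)-5-hydroxy-3-methylpent-3-en-1-yl]-2,5,5,8a-tetramethyldecahydronaphthalen-2-ol
Product: 24 (2E)-5-[(1R,2S,4aR,8aS)-2-hydroxy-2,5,5,8a-tetramethyldecahydronaphthalen-1-yl]-3-methylpent-2-en-1-yl acetate (target)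
Conditions: Ac2O (1.2 equiv), pyridine, DMAP (5 mol%), CH2Cl2, 0 °C
Reagents that add atoms: acetic anhydride (CC(=O)OC(C)=O)
Why: Acylation with acetic anhydride and pyridine takes the primary allylic hydroxyl and leaves the hindered, axial tertiary 8-hydroxyl untouched.

**Compound list**
1 | 2,2-dimethylpent-4-enal | O=CC(C)(C)CC=C | starting material
2 | (2E)-4,4-dimethylhepta-2,6-dienal | O=C/C=C/C(C)(C)CC=C | intermediate
3 | (5E)-7,7-dimethoxy-4,4-dimethylhepta-1,5-diene | COC(OC)/C=C/C(C)(C)CC=C | intermediate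
4 | pent-3-yn-2-one | CC#CC(C)=O | starting material
5 | (3Z)-4-iodopent-3-en-2-one | I/C(C)=C\C(C)=O | intermediate
6 | 9-[(5E)-7,7-dimethoxy-4,4-dimethylhept-5-en-1-yl]-9-borabicyclo[3.3.1]nonane | COC(OC)/C=C/C(C)(C)CCCB1C2CCCC1CCC2 | intermediate
7 | (3Z,9E)-11,11-dimethoxy-4,8,8-trimethylundeca-3,9-dien-2-one | COC(OC)/C=C/C(C)(C)CCC/C(C)=C\C(C)=O | intermediate
8 | lithium (3Z,9E)-11,11-dimethoxy-4,8,8-trimethylundeca-1,3,9-trien-2-olate | COC(OC)/C=C/C(C)(C)CCC/C(C)=C\C(=C)[O-].[Li+] | intermediate
9 | (3Z,9E)-11,11-dimethoxy-4,8,8-trimethylundeca-1,3,9-trien-2-yl acetate | COC(OC)/C=C/C(C)(C)CCC/C(C)=C\C(=C)OC(C)=O | intermediate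
10 | (3Z,9E)-4,8,8-trimethyl-11-oxoundeca-1,3,9-trien-2-yl acetate | O=C/C=C/C(C)(C)CCC/C(C)=C\C(=C)OC(C)=O | intermediate
11 | iminium trifluoroacetate of 10 with (2R,5R)-5-benzyl-2-tert-butyl-3-methylimidazolidin-4-one | CN1C(=O)[C@@H](Cc2ccccc2)[N+](=C/C=C/C(C)(C)CCC/C(C)=C\C(=C)OC(C)=O)[C@H]1C(C)(C)C.[O-]C(=O)C(F)(F)F | intermediate
12 | (4R,4aR,8aS)-4-formyl-5,5,8a-trimethyl-3,4,4a,5,6,7,8,8a-octahydronaphthalen-2-yl acetate | C=1[C@@]2(C)CCCC(C)(C)[C@H]2[C@H](C=O)CC=1OC(C)=O | intermediate
13 | (4aR,8aS)-5,5,8a-trimethyl-3,4,4a,5,6,7,8,8a-octahydronaphthalen-2-yl acetate | C=1[C@@]2(C)CCCC(C)(C)[C@H]2CCC=1OC(C)=O | intermediate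
14 | lithium (4aR,8aS)-5,5,8a-trimethyl-3,4,4a,5,6,7,8,8a-octahydronaphthalen-2-olate | C=1[C@@]2(C)CCCC(C)(C)[C@H]2CCC=1[O-].[Li+] | intermediate
15 | (1R,4aR,8aS)-5,5,8a-trimethyl-1-(prop-2-yn-1-yl)octahydronaphthalen-2(1H)-one | C#CC[C@@H]1[C@@]2(C)CCCC(C)(C)[C@H]2CCC1=O | intermediate
16 | (1R,2S,4aR,8aS)-2,5,5,8a-tetramethyl-1-(prop-2-yn-1-yl)decahydronaphthalen-2-ol | C#CC[C@@H]1[C@@]2(C)CCCC(C)(C)[C@H]2CC[C@]1(C)O | intermediate
17 | dicyclohexyl{(1E)-3-[(1R,2S,4aR,8aS)-2-hydroxy-2,5,5,8a-tetramethyldecahydronaphthalen-1-yl]prop-1-en-1-yl}borane | C1CCCCC1B(/C=C/C[C@@H]2[C@@]3(C)CCCC(C)(C)[C@H]3CC[C@]2(C)O)C1CCCCC1 | intermediate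
18 | 3-[(1R,2S,4aR,8aS)-2-hydroxy-2,5,5,8a-tetramethyldecahydronaphthalen-1-yl]propanal | O=CCC[C@@H]1[C@@]2(C)CCCC(C)(C)[C@H]2CC[C@]1(C)O | intermediate
19 | (4aS,6aR,10aS,10bR)-4a,7,7,10a-tetramethyldodecahydro-1H-benzo[f]chromen-3-ol (lactol as anomer mixture; ring-closed tautomer of 18) | OC1CC[C@@H]2[C@@]3(C)CCCC(C)(C)[C@H]3CC[C@]2(C)O1 | intermediate
20 | (1R,2S,4aR,8aS)-1-(but-3-yn-1-yl)-2,5,5,8a-tetramethyldecahydronaphthalen-2-ol | C#CCC[C@@H]1[C@@]2(C)CCCC(C)(C)[C@H]2CC[C@]1(C)O | intermediate
21 | (E)-alkenyl(dimethyl)alane from 20, 8-O-dimethylaluminium alkoxide | C[Al](C)/C=C(\C)CC[C@@H]1[C@@]2(C)CCCC(C)(C)[C@H]2CC[C@]1(C)O[Al](C)C | intermediate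
22 | lithium (E)-alkenyl(butyl)dimethylaluminate from 21, 8-O-dimethylaluminium alkoxide | [Li+].CCCC[Al-](C)(C)/C=C(\C)CC[C@@H]1[C@@]2(C)CCCC(C)(C)[C@H]2CC[C@]1(C)O[Al](C)C | intermediate
23 | (1R,2S,4aR,8aS)-1-[(3E)-5-hydroxy-3-methylpent-3-en-1-yl]-2,5,5,8a-tetramethyldecahydronaphthalen-2-ol | OC/C=C(\C)CC[C@@H]1[C@@]2(C)CCCC(C)(C)[C@H]2CC[C@]1(C)O | intermediate
24 | (2E)-5-[(1R,2S,4aR,8aS)-2-hydroxy-2,5,5,8a-tetramethyldecahydronaphthalen-1-yl]-3-methylpent-2-en-1-yl acetate | CC(=O)OC/C=C(\C)CC[C@@H]1[C@@]2(C)CCCC(C)(C)[C@H]2CC[C@]1(C)O | target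

**Step count and risks**
Total steps: 13. Longest linear sequence: 12 steps (steps 1, 2 and 4 to 13, from 1); step 3 is a one-step side branch.

Steps most likely to fail:

1. Step 6. The fully substituted diene terminus may add too slowly to the iminium ion, so that catalyst turnover lags, the enol acetate is lost by hydrolysis or by acylating the amine, and an uncatalysed racemic background reaction takes over. Fallback: auxiliary control with a strong Lewis acid, setting out from 7. Mild hydrolysis (PPTS, acetone/water) would give the keto enal F1, and Pinnick oxidation (NaClO2, NaH2PO4, 2-methylbut-2-ene) the acid F2. Pivaloyl chloride and Et3N (THF, −20 °C) would give the pivaloyl mixed anhydride F3, which is used in the same flask to acylate (R)-4-benzyl-1,3-oxazolidin-2-one in the presence of LiCl and would give the imide F4. Kinetic silylation (LiN(iPr)2, TBSCl, HMPA, THF, −78 °C) would give the silyl dienol ether F5. Me2AlCl (1.4 equiv, CH2Cl2, −30 °C) should then close both rings through the chelated s-cis acyl oxazolidinone, with the same Z-diene constraint and diene approach anti to the benzyl group, to give the cycloadduct F6. LiOH/H2O2 would give the acid F7, which is converted into the Barton ester F8 (N-hydroxypyridine-2-thione, DCC) and reduced under visible light with tert-butanethiol to the silyl enol ether F9. MeLi (THF/DMPU, 0 °C to rt) would cleave the Si–O bond and the fallback comes back to the route at 14.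

2. Step 8. C-Alkylation at the neopentyl-type C-9 may be slow, so that proton exchange between enolate, product and lithium tert-butoxide erodes the regiochemistry, gives over-alkylation and lets C-9 epimerise. Fallback: decarboxylative allylation under neutral conditions, setting out from 14. Allyl chloroformate (THF, TMEDA, −78 °C) would give the allyl enol carbonate F10, and Pd(PPh3)4 (THF, rt) the C-9 allyl ketone F11 by Tsuji decarboxylative allylation, with ion-pair collapse on the convex face. MeMgBr/CeCl3 would give the carbinol F12, and 9-BBN followed by NaOH/H2O2 the diol F13. Parikh–Doering oxidation of the primary alcohol (SO3·pyridine, DMSO, iPr2NEt) would give hydroxy aldehyde 18, which closes to the lactol, and the fallback comes back to the route at 19.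

3. Step 9. The ketone may enolise instead of adding the nucleophile, or axial and equatorial attack at C-8 may compete. Fallback: the methyl group is introduced as a methylene, setting out from 15. Corey–Chaykovsky reaction with dimethylsulfoxonium methylide (Me3S(O)I, NaH, DMSO, rt) adds reversibly and should deliver CH2 equatorially, giving the spiro-epoxide F14 with the oxygen axial on the β-face. LiEt3BH (THF, 0 °C) would open it at the CH2 carbon, and the fallback comes back to the route at 16.

Further compounds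
F1 | step 6 | (2E,8Z)-4,4,8-trimethyl-10-oxoundeca-2,8-dienal | O=C/C=C/C(C)(C)CCC/C(C)=C\C(C)=O
F2 | step 6 | (2E,8Z)-4,4,8-trimethyl-10-oxoundeca-2,8-dienoic acid | OC(=O)/C=C/C(C)(C)CCC/C(C)=C\C(C)=O
F3 | step 6 | (2E,8Z)-4,4,8-trimethyl-10-oxoundeca-2,8-dienoic 2,2-dimethylpropanoic anhydride | CC(C)(C)C(=O)OC(=O)/C=C/C(C)(C)CCC/C(C)=C\C(C)=O
F4 | step 6 | (4R)-4-benzyl-3-[(2E,8Z)-4,4,8-trimethyl-10-oxoundeca-2,8-dienoyl]-1,3-oxazolidin-2-one | O=C(/C=C/C(C)(C)CCC/C(C)=C\C(C)=O)N1[C@H](Cc2ccccc2)COC1=O
F5 | step 6 | tert-butyldimethylsilyl dienol ether of F4 (2-silyloxy-1,3-diene, 8Z) | O=C(/C=C/C(C)(C)CCC/C(C)=C\C(=C)O[Si](C)(C)C(C)(C)C)N1[C@H](Cc2ccccc2)COC1=O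
F6 | step 6 | cis-fused cycloadduct, C-6 acyl oxazolidinone (β), C-8 silyl enol ether | C=1[C@@]2(C)CCCC(C)(C)[C@H]2[C@H](C(=O)N3[C@H](Cc4ccccc4)COC3=O)CC=1O[Si](C)(C)C(C)(C)C
F7 | step 6 | C-6 carboxylic acid of the cycloadduct | C=1[C@@]2(C)CCCC(C)(C)[C@H]2[C@H](C(O)=O)CC=1O[Si](C)(C)C(C)(C)C
F8 | step 6 | Barton ester (2-thioxopyridin-1(2H)-yl ester) of F7 | C=1[C@@]2(C)CCCC(C)(C)[C@H]2[C@H](C(=O)ON3C=CC=CC3=S)CC=1O[Si](C)(C)C(C)(C)C
F9 | step 6 | tert-butyldimethylsilyl enol ether corresponding to 13 | C=1[C@@]2(C)CCCC(C)(C)[C@H]2CCC=1O[Si](C)(C)C(C)(C)C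
F10 | step 8 | allyl (4aR,8aS)-5,5,8a-trimethyl-3,4,4a,5,6,7,8,8a-octahydronaphthalen-2-yl carbonate | C=1[C@@]2(C)CCCC(C)(C)[C@H]2CCC=1OC(=O)OCC=C
F11 | step 8 | (1R,4aR,8aS)-5,5,8a-trimethyl-1-(prop-2-en-1-yl)octahydronaphthalen-2(1H)-one | C=CC[C@@H]1[C@@]2(C)CCCC(C)(C)[C@H]2CCC1=O
F12 | step 8 | (1R,2S,4aR,8aS)-2,5,5,8a-tetramethyl-1-(prop-2-en-1-yl)decahydronaphthalen-2-ol | C=CC[C@@H]1[C@@]2(C)CCCC(C)(C)[C@H]2CC[C@]1(C)O
F13 | step 8 | (1R,2S,4aR,8aS)-1-(3-hydroxypropyl)-2,5,5,8a-tetramethyldecahydronaphthalen-2-ol | OCCC[C@@H]1[C@@]2(C)CCCC(C)(C)[C@H]2CC[C@]1(C)O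
F14 | step 9 | spiro-epoxide at C-8 of 15 (oxygen β, CH2 α) | C#CC[C@@H]1[C@@]2(C)CCCC(C)(C)[C@H]2CC[C@@]13CO3
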